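**Retrosynthetic overview**
- Target ⇐ hydrogenolysis of five aryl benzyl ethers. The phenol of the carbinol ring is carried as an aryl bromide (Br → Bpin → OH), so that this benzylic carbinol cannot ionise.
- Cyclopentane ring of the indane (last ring formed) ⇐ intramolecular Friedel–Crafts alkylation of the 3,5-dibenzyloxyphenyl ring A by the 4-benzyloxybenzylic cation of an open-chain 1,4-diol. This sets C-3 trans to the C-2 aryl.
- Diol ⇐ lactol + ArMgBr ⇐ all-trans γ-butyrolactone (temporary ring, formed first). Base equilibration of this lactone fixes C-2.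
- Lactone ⇐ 1,1-disubstituted alkene (hydroboration, oxidative lactonisation) ⇐ aryl ketone ⇐ Weinreb amide.
- Key C–C bond: magnesium-catalysed Evans anti-aldol of an N-arylacetyl oxazolidinone with 4-bromobenzaldehyde, which sets the carbinol carbon and C-1.

Reading of the target (assumed from the SMILES): indane C-1 is S and bears the (R)-carbinol, C-2 is S (3,5-dihydroxyphenyl), C-3 is R (4-hydroxyphenyl); the C-1 side chain and C-2 aryl are cis, the C-2 and C-3 aryls trans.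

**Step 1**
Reactants: 1 methyl 2-(3,5-dihydroxyphenyl)acetate
Product: 2 methyl 2-[3,5-bis(benzyloxy)phenyl]acetate
Conditions: BnBr, K2CO3, DMF, 60 °C
Reagents that add atoms: benzyl bromide, BrCc1ccccc1
Why: Williamson etherification of both phenols; K2CO3 is too weak to enolise the arylacetate, so only O-benzylation occurs.

**Step 2**
Reactants: 2 methyl 2-[3,5-bis(benzyloxy)phenyl]acetate
Product: 3 2-[3,5-bis(benzyloxy)phenyl]acetic acid
Conditions: LiOH, THF/MeOH/H2O, rt; then 1 M HCl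
Reagents that add atoms: lithium hydroxide, [Li+].[OH-]
Why: Ester saponification followed by acidification; the benzyl ethers are inert.

**Step 3**
Reactants: 3 2-[3,5-bis(benzyloxy)phenyl]acetic acid; 4 (R)-4-benzyloxazolidin-2-one
Product: 6 (R)-4-benzyl-3-{2-[3,5-bis(benzyloxy)phenyl]acetyl}oxazolidin-2-one, via mixed pivalic anhydride 5 (not isolated)
Conditions: PivCl, Et3N, THF, −20 °C; then 4, LiCl, −20 °C → rt
Reagents that add atoms: pivaloyl chloride, CC(C)(C)C(Cl)=O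
Why: N-acylation of the Evans auxiliary by the in situ mixed anhydride (LiCl/Et3N variant), which needs no strong base and leaves the auxiliary stereocentre untouched.

**Step 4**
Reactants: 6 (R)-4-benzyl-3-{2-[3,5-bis(benzyloxy)phenyl]acetyl}oxazolidin-2-one; 7 4-bromobenzaldehyde
Product: 9 (R)-4-benzyl-3-{(2S,3R)-2-[3,5-bis(benzyloxy)phenyl]-3-(4-bromophenyl)-3-hydroxypropanoyl}oxazolidin-2-one, via O-trimethylsilyl aldol adduct 8 (not isolated)
Conditions: MgCl2 (20 mol %), Et3N, TMSCl, EtOAc, rt, 24 h; then TFA (cat.), MeOH, rt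
Reagents that add atoms: chlorotrimethylsilane, C[Si](C)(C)Cl
Why: Evans magnesium-halide-catalysed direct anti-aldol reaction (key fragment union): soft enolisation gives the chelated Z-enolate, the aldehyde adds to the face away from the auxiliary benzyl group through a boat transition state to set C-2 (S) and C-3 (R) anti, and in situ silylation stops retro-aldol.

**Step 5**
Reactants: 9 (R)-4-benzyl-3-{(2S,3R)-2-[3,5-bis(benzyloxy)phenyl]-3-(4-bromophenyl)-3-hydroxypropanoyl}oxazolidin-2-one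
Product: 10 (2S,3R)-2-[3,5-bis(benzyloxy)phenyl]-3-(4-bromophenyl)-3-hydroxy-N-methoxy-N-methylpropanamide
Conditions: AlMe3, MeNHOMe·HCl, CH2Cl2, −20 → 0 °C; 0.5 M HCl work-up
Reagents that add atoms: N,O-dimethylhydroxylamine hydrochloride, CNOC.Cl
Why: Weinreb transamination of the imide by the aluminium amide, directed to the exocyclic carbonyl by the free β-hydroxyl, releases the auxiliary without touching either stereocentre.

**Step 6**
Reactants: 10 (2S,3R)-2-[3,5-bis(benzyloxy)phenyl]-3-(4-bromophenyl)-3-hydroxy-N-methoxy-N-methylpropanamide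
Product: 11 (2S,3R)-2-[3,5-bis(benzyloxy)phenyl]-3-(4-bromophenyl)-3-[(tert-butyldimethylsilyl)oxy]-N-methoxy-N-methylpropanamide
Conditions: TBSOTf, 2,6-lutidine, CH2Cl2, 0 °C
Reagents that add atoms: tert-butyldimethylsilyl trifluoromethanesulfonate, CC(C)(C)[Si](C)(C)OS(=O)(=O)C(F)(F)F
Why: Silyl ether formation protects the carbinol against retro-aldol and oxidation in the following steps.

**Step 7**
Reactants: 12 5-bromobenzene-1,3-diol
Product: 13 1,3-bis(benzyloxy)-5-bromobenzene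
Conditions: BnBr, K2CO3, DMF, 60 °C
Reagents that add atoms: benzyl bromide, BrCc1ccccc1
Why: Williamson etherification of both phenols gives the aryl bromide needed for the Grignard reagent.

**Step 8**
Reactants: 11 (2S,3R)-2-[3,5-bis(benzyloxy)phenyl]-3-(4-bromophenyl)-3-[(tert-butyldimethylsilyl)oxy]-N-methoxy-N-methylpropanamide; 13 1,3-bis(benzyloxy)-5-bromobenzene
Product: 15 (2S,3R)-1,2-bis[3,5-bis(benzyloxy)phenyl]-3-(4-bromophenyl)-3-[(tert-butyldimethylsilyl)oxy]propan-1-one, via [3,5-bis(benzyloxy)phenyl]magnesium bromide 14 (not isolated)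
Conditions: 13, Mg (I2 cat.), THF, 50 °C; then 11, THF, 0 °C → rt; aq. NH4Cl
Reagents that add atoms: magnesium, [Mg]
Why: Grignard addition to the Weinreb amide stops at the chelated tetrahedral intermediate, so the epimerisable ketone appears only on quench, and the aryl bromide of 11 does not exchange with an arylmagnesium halide.

**Step 9**
Reactants: 15 (2S,3R)-1,2-bis[3,5-bis(benzyloxy)phenyl]-3-(4-bromophenyl)-3-[(tert-butyldimethylsilyl)oxy]propan-1-one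
Product: 16 tert-butyl{[(1R,2R)-2,3-bis[3,5-bis(benzyloxy)phenyl]-1-(4-bromophenyl)but-3-en-1-yl]oxy}dimethylsilane
Conditions: Cp2TiMe2 (3 equiv), toluene, 65 °C, dark
Reagents that add atoms: dimethyltitanocene, C[Ti](C)(C1C=CC=C1)C1C=CC=C1
Why: Petasis methylenation with the non-basic titanium methylidene converts the hindered, enolisable ketone into the 1,1-disubstituted alkene without epimerisation or β-elimination (the descriptor at C-2 changes only through CIP priorities).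

**Step 10**
Reactants: 16 tert-butyl{[(1R,2R)-2,3-bis[3,5-bis(benzyloxy)phenyl]-1-(4-bromophenyl)but-3-en-1-yl]oxy}dimethylsilane
Product: 18 (2RS,3S,4R)-2,3-bis[3,5-bis(benzyloxy)phenyl]-4-(4-bromophenyl)-4-[(tert-butyldimethylsilyl)oxy]butan-1-ol, via primary alkylborane 17 (not isolated)
Conditions: BH3·THF, THF, 0 °C → rt; then NaOH, H2O2, 0 °C → rt
Reagents that add atoms: borane–tetrahydrofuran, [BH3-][O+]1CCCC1; hydrogen peroxide, OO
Why: Brown hydroboration–oxidation puts oxygen on the terminal carbon of the α-substituted styrene; the new benzylic centre forms unselectively, which does not matter because step 13 equilibrates it.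

**Step 11**
Reactants: 18 (2RS,3S,4R)-2,3-bis[3,5-bis(benzyloxy)phenyl]-4-(4-bromophenyl)-4-[(tert-butyldimethylsilyl)oxy]butan-1-ol
Product: 19 (1R,2S,3RS)-2,3-bis[3,5-bis(benzyloxy)phenyl]-1-(4-bromophenyl)butane-1,4-diol
Conditions: TBAF, THF, rt
Reagents that add atoms: none
Why: Fluoride-mediated desilylation frees the secondary carbinol for lactonisation.

**Step 12**
Reactants: 19 (1R,2S,3RS)-2,3-bis[3,5-bis(benzyloxy)phenyl]-1-(4-bromophenyl)butane-1,4-diol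
Product: 21 (4S,5R)-3,4-bis[3,5-bis(benzyloxy)phenyl]-5-(4-bromophenyl)dihydrofuran-2(3H)-one (C-3 epimers), via lactol 20 (not isolated)
Conditions: TEMPO (20 mol %), PhI(OAc)2 (2.5 equiv), CH2Cl2, rt
Reagents that add atoms: none
Why: TEMPO/PhI(OAc)2 oxidative lactonisation: the primary alcohol is oxidised selectively, the aldehyde closes onto the secondary hydroxyl and the lactol is oxidised on to the γ-lactone.

**Step 13**
Reactants: 21 (4S,5R)-3,4-bis[3,5-bis(benzyloxy)phenyl]-5-(4-bromophenyl)dihydrofuran-2(3H)-one (C-3 epimers)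
Product: 22 (3S,4S,5R)-3,4-bis[3,5-bis(benzyloxy)phenyl]-5-(4-bromophenyl)dihydrofuran-2(3H)-one (all-trans)
Conditions: DBU (0.5 equiv), toluene, 40 °C
Reagents that add atoms: none
Why: Thermodynamic epimerisation through the lactone enolate places the C-3 aryl trans to the C-4 aryl, which fixes the third stereocentre (3S, the future indane C-2).

**Step 14**
Reactants: 22 (3S,4S,5R)-3,4-bis[3,5-bis(benzyloxy)phenyl]-5-(4-bromophenyl)dihydrofuran-2(3H)-one
Product: 23 (3S,4S,5R)-3,4-bis[3,5-bis(benzyloxy)phenyl]-5-(4-bromophenyl)tetrahydrofuran-2-ol (anomers)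
Conditions: i-Bu2AlH, CH2Cl2, −78 °C; aq. KNaC4H4O6
Reagents that add atoms: none
Why: Partial reduction of the lactone stops at the lactol because the tetrahedral aluminate is stable at −78 °C.

**Step 15**
Reactants: 23 (3S,4S,5R)-3,4-bis[3,5-bis(benzyloxy)phenyl]-5-(4-bromophenyl)tetrahydrofuran-2-ol; 24 1-(benzyloxy)-4-bromobenzene
Product: 26 (1RS,2S,3S,4R)-1-[4-(benzyloxy)phenyl]-2,3-bis[3,5-bis(benzyloxy)phenyl]-4-(4-bromophenyl)butane-1,4-diol, via [4-(benzyloxy)phenyl]magnesium bromide 25 (not isolated)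
Conditions: 24, Mg (I2 cat.), THF, 50 °C; then 23, THF, 0 °C → rt; aq. NH4Cl
Reagents that add atoms: magnesium, [Mg]
Why: Grignard addition to the open hydroxy-aldehyde form of the lactol gives the 1,4-diol; the new carbinol is an epimer mixture, which is harmless because it is ionised in the next step.

**Step 16**
Reactants: 26 (1RS,2S,3S,4R)-1-[4-(benzyloxy)phenyl]-2,3-bis[3,5-bis(benzyloxy)phenyl]-4-(4-bromophenyl)butane-1,4-diol
Product: 27 (R)-{(1S,2S,3R)-4,6-bis(benzyloxy)-3-[4-(benzyloxy)phenyl]-2-[3,5-bis(benzyloxy)phenyl]-2,3-dihydro-1H-inden-1-yl}(4-bromophenyl)methanol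
Conditions: TsOH·H2O (10 mol %), HFIP/CH2Cl2 (1:4), 0.01 M, 0 °C
Reagents that add atoms: none
Why: Intramolecular Friedel–Crafts alkylation: only the 4-benzyloxybenzylic alcohol ionises (the 4-bromophenyl carbinol does not), the cation is captured by the activated ortho position of ring A in a five-membered ring closure, and the new C-3 aryl settles trans to the C-2 aryl.

**Step 17**
Reactants: 27 (R)-{(1S,2S,3R)-4,6-bis(benzyloxy)-3-[4-(benzyloxy)phenyl]-2-[3,5-bis(benzyloxy)phenyl]-2,3-dihydro-1H-inden-1-yl}(4-bromophenyl)methanol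
Product: 28 (R)-{(1S,2S,3R)-4,6-bis(benzyloxy)-3-[4-(benzyloxy)phenyl]-2-[3,5-bis(benzyloxy)phenyl]-2,3-dihydro-1H-inden-1-yl}[4-(4,4,5,5-tetramethyl-1,3,2-dioxaborolan-2-yl)phenyl]methanol
Conditions: B2pin2, Pd(dppf)Cl2 (5 mol %), KOAc, 1,4-dioxane, 90 °C
Reagents that add atoms: bis(pinacolato)diboron, CC1(C)OB(OC1(C)C)B1OC(C)(C)C(C)(C)O1
Why: Miyaura borylation of the aryl bromide tolerates the free secondary alcohol and the benzyl ethers.

**Step 18**
Reactants: 28 (R)-{(1S,2S,3R)-4,6-bis(benzyloxy)-3-[4-(benzyloxy)phenyl]-2-[3,5-bis(benzyloxy)phenyl]-2,3-dihydro-1H-inden-1-yl}[4-(4,4,5,5-tetramethyl-1,3,2-dioxaborolan-2-yl)phenyl]methanol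
Product: 29 4-[(R)-{(1S,2S,3R)-4,6-bis(benzyloxy)-3-[4-(benzyloxy)phenyl]-2-[3,5-bis(benzyloxy)phenyl]-2,3-dihydro-1H-inden-1-yl}(hydroxy)methyl]phenol
Conditions: H2O2 (30 % aq.), NaOH, THF/H2O, 0 °C; then aq. NH4Cl
Reagents that add atoms: hydrogen peroxide, OO
Why: Oxidation of the arylboronate (1,2-aryl shift from boron to oxygen) gives the phenol and touches no stereocentre.

**Step 19**
Reactants: 29 4-[(R)-{(1S,2S,3R)-4,6-bis(benzyloxy)-3-[4-(benzyloxy)phenyl]-2-[3,5-bis(benzyloxy)phenyl]-2,3-dihydro-1H-inden-1-yl}(hydroxy)methyl]phenol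
Product: 30 (1S,2S,3R)-2-(3,5-dihydroxyphenyl)-1-[(R)-hydroxy(4-hydroxyphenyl)methyl]-3-(4-hydroxyphenyl)-2,3-dihydro-1H-indene-4,6-diol
Conditions: H2 (1 atm), Pd/C (10 wt % Pd), EtOAc/MeOH, rt
Reagents that add atoms: none
Why: Hydrogenolysis of the five aryl benzyl ethers under neutral conditions avoids the acid that would ionise the p-hydroxybenzylic alcohol towards a second ring closure.

**Compound list**
1 | methyl 2-(3,5-dihydroxyphenyl)acetate | COC(=O)Cc1cc(O)cc(O)c1 | starting material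
2 | methyl 2-[3,5-bis(benzyloxy)phenyl]acetate | COC(=O)Cc1cc(OCc2ccccc2)cc(OCc2ccccc2)c1 | intermediate
3 | 2-[3,5-bis(benzyloxy)phenyl]acetic acid | OC(=O)Cc1cc(OCc2ccccc2)cc(OCc2ccccc2)c1 | intermediate
4 | (R)-4-benzyloxazolidin-2-one | O=C1N[C@H](Cc2ccccc2)CO1 | starting material
5 | 2-[3,5-bis(benzyloxy)phenyl]acetic pivalic anhydride | CC(C)(C)C(=O)OC(=O)Cc1cc(OCc2ccccc2)cc(OCc2ccccc2)c1 | intermediate
6 | (R)-4-benzyl-3-{2-[3,5-bis(benzyloxy)phenyl]acetyl}oxazolidin-2-one | O=C(Cc1cc(OCc2ccccc2)cc(OCc2ccccc2)c1)N1[C@H](Cc2ccccc2)COC1=O | intermediate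
7 | 4-bromobenzaldehyde | O=Cc1ccc(Br)cc1 | starting material
8 | (R)-4-benzyl-3-{(2S,3R)-2-[3,5-bis(benzyloxy)phenyl]-3-(4-bromophenyl)-3-[(trimethylsilyl)oxy]propanoyl}oxazolidin-2-one | O=C([C@@H](c1cc(OCc2ccccc2)cc(OCc2ccccc2)c1)[C@@H](O[Si](C)(C)C)c1ccc(Br)cc1)N1[C@H](Cc2ccccc2)COC1=O | intermediate
9 | (R)-4-benzyl-3-{(2S,3R)-2-[3,5-bis(benzyloxy)phenyl]-3-(4-bromophenyl)-3-hydroxypropanoyl}oxazolidin-2-one | O=C([C@@H](c1cc(OCc2ccccc2)cc(OCc2ccccc2)c1)[C@@H](O)c1ccc(Br)cc1)N1[C@H](Cc2ccccc2)COC1=O | intermediate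
10 | (2S,3R)-2-[3,5-bis(benzyloxy)phenyl]-3-(4-bromophenyl)-3-hydroxy-N-methoxy-N-methylpropanamide | CON(C)C(=O)[C@@H](c1cc(OCc2ccccc2)cc(OCc2ccccc2)c1)[C@@H](O)c1ccc(Br)cc1 | intermediate
11 | (2S,3R)-2-[3,5-bis(benzyloxy)phenyl]-3-(4-bromophenyl)-3-[(tert-butyldimethylsilyl)oxy]-N-methoxy-N-methylpropanamide | CON(C)C(=O)[C@@H](c1cc(OCc2ccccc2)cc(OCc2ccccc2)c1)[C@@H](O[Si](C)(C)C(C)(C)C)c1ccc(Br)cc1 | intermediate
12 | 5-bromobenzene-1,3-diol | Oc1cc(O)cc(Br)c1 | starting material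
13 | 1,3-bis(benzyloxy)-5-bromobenzene | Brc1cc(OCc2ccccc2)cc(OCc2ccccc2)c1 | intermediate
14 | [3,5-bis(benzyloxy)phenyl]magnesium bromide | Br[Mg]c1cc(OCc2ccccc2)cc(OCc2ccccc2)c1 | intermediate
15 | (2S,3R)-1,2-bis[3,5-bis(benzyloxy)phenyl]-3-(4-bromophenyl)-3-[(tert-butyldimethylsilyl)oxy]propan-1-one | O=C(c1cc(OCc2ccccc2)cc(OCc2ccccc2)c1)[C@@H](c1cc(OCc2ccccc2)cc(OCc2ccccc2)c1)[C@@H](O[Si](C)(C)C(C)(C)C)c1ccc(Br)cc1 | intermediate
16 | tert-butyl{[(1R,2R)-2,3-bis[3,5-bis(benzyloxy)phenyl]-1-(4-bromophenyl)but-3-en-1-yl]oxy}dimethylsilane | C=C(c1cc(OCc2ccccc2)cc(OCc2ccccc2)c1)[C@@H](c1cc(OCc2ccccc2)cc(OCc2ccccc2)c1)[C@@H](O[Si](C)(C)C(C)(C)C)c1ccc(Br)cc1 | intermediate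
17 | {(2RS,3S,4R)-2,3-bis[3,5-bis(benzyloxy)phenyl]-4-(4-bromophenyl)-4-[(tert-butyldimethylsilyl)oxy]butyl}borane | [BH2]CC(c1cc(OCc2ccccc2)cc(OCc2ccccc2)c1)[C@@H](c1cc(OCc2ccccc2)cc(OCc2ccccc2)c1)[C@@H](O[Si](C)(C)C(C)(C)C)c1ccc(Br)cc1 | intermediate
18 | (2RS,3S,4R)-2,3-bis[3,5-bis(benzyloxy)phenyl]-4-(4-bromophenyl)-4-[(tert-butyldimethylsilyl)oxy]butan-1-ol | OCC(c1cc(OCc2ccccc2)cc(OCc2ccccc2)c1)[C@@H](c1cc(OCc2ccccc2)cc(OCc2ccccc2)c1)[C@@H](O[Si](C)(C)C(C)(C)C)c1ccc(Br)cc1 | intermediate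
19 | (1R,2S,3RS)-2,3-bis[3,5-bis(benzyloxy)phenyl]-1-(4-bromophenyl)butane-1,4-diol | OCC(c1cc(OCc2ccccc2)cc(OCc2ccccc2)c1)[C@@H](c1cc(OCc2ccccc2)cc(OCc2ccccc2)c1)[C@@H](O)c1ccc(Br)cc1 | intermediate
20 | (4S,5R)-3,4-bis[3,5-bis(benzyloxy)phenyl]-5-(4-bromophenyl)tetrahydrofuran-2-ol (C-2 and C-3 epimers) | OC1O[C@@H](c2ccc(Br)cc2)[C@H](c2cc(OCc3ccccc3)cc(OCc3ccccc3)c2)C1c1cc(OCc2ccccc2)cc(OCc2ccccc2)c1 | intermediate
21 | (4S,5R)-3,4-bis[3,5-bis(benzyloxy)phenyl]-5-(4-bromophenyl)dihydrofuran-2(3H)-one (C-3 epimers) | O=C1O[C@@H](c2ccc(Br)cc2)[C@H](c2cc(OCc3ccccc3)cc(OCc3ccccc3)c2)C1c1cc(OCc2ccccc2)cc(OCc2ccccc2)c1 | intermediate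
22 | (3S,4S,5R)-3,4-bis[3,5-bis(benzyloxy)phenyl]-5-(4-bromophenyl)dihydrofuran-2(3H)-one (all-trans) | O=C1O[C@@H](c2ccc(Br)cc2)[C@H](c2cc(OCc3ccccc3)cc(OCc3ccccc3)c2)[C@H]1c1cc(OCc2ccccc2)cc(OCc2ccccc2)c1 | intermediate
23 | (3S,4S,5R)-3,4-bis[3,5-bis(benzyloxy)phenyl]-5-(4-bromophenyl)tetrahydrofuran-2-ol (anomers) | OC1O[C@@H](c2ccc(Br)cc2)[C@H](c2cc(OCc3ccccc3)cc(OCc3ccccc3)c2)[C@H]1c1cc(OCc2ccccc2)cc(OCc2ccccc2)c1 | intermediate
24 | 1-(benzyloxy)-4-bromobenzene | Brc1ccc(OCc2ccccc2)cc1 | starting material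
25 | [4-(benzyloxy)phenyl]magnesium bromide | Br[Mg]c1ccc(OCc2ccccc2)cc1 | intermediate
26 | (1RS,2S,3S,4R)-1-[4-(benzyloxy)phenyl]-2,3-bis[3,5-bis(benzyloxy)phenyl]-4-(4-bromophenyl)butane-1,4-diol | O[C@@H](c1ccc(Br)cc1)[C@H](c1cc(OCc2ccccc2)cc(OCc2ccccc2)c1)[C@@H](c1cc(OCc2ccccc2)cc(OCc2ccccc2)c1)C(O)c1ccc(OCc2ccccc2)cc1 | intermediate
27 | (R)-{(1S,2S,3R)-4,6-bis(benzyloxy)-3-[4-(benzyloxy)phenyl]-2-[3,5-bis(benzyloxy)phenyl]-2,3-dihydro-1H-inden-1-yl}(4-bromophenyl)methanol | O(Cc1ccccc1)c1ccc([C@@H]2c3c(OCc4ccccc4)cc(OCc4ccccc4)cc3[C@@H]([C@@H](O)c3ccc(Br)cc3)[C@H]2c2cc(OCc3ccccc3)cc(OCc3ccccc3)c2)cc1 | intermediate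
28 | (R)-{(1S,2S,3R)-4,6-bis(benzyloxy)-3-[4-(benzyloxy)phenyl]-2-[3,5-bis(benzyloxy)phenyl]-2,3-dihydro-1H-inden-1-yl}[4-(4,4,5,5-tetramethyl-1,3,2-dioxaborolan-2-yl)phenyl]methanol | O(Cc1ccccc1)c1ccc([C@@H]2c3c(OCc4ccccc4)cc(OCc4ccccc4)cc3[C@@H]([C@@H](O)c3ccc(B4OC(C)(C)C(C)(C)O4)cc3)[C@H]2c2cc(OCc3ccccc3)cc(OCc3ccccc3)c2)cc1 | intermediate
29 | 4-[(R)-{(1S,2S,3R)-4,6-bis(benzyloxy)-3-[4-(benzyloxy)phenyl]-2-[3,5-bis(benzyloxy)phenyl]-2,3-dihydro-1H-inden-1-yl}(hydroxy)methyl]phenol | O(Cc1ccccc1)c1ccc([C@@H]2c3c(OCc4ccccc4)cc(OCc4ccccc4)cc3[C@@H]([C@@H](O)c3ccc(O)cc3)[C@H]2c2cc(OCc3ccccc3)cc(OCc3ccccc3)c2)cc1 | intermediate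
30 | (1S,2S,3R)-2-(3,5-dihydroxyphenyl)-1-[(R)-hydroxy(4-hydroxyphenyl)methyl]-3-(4-hydroxyphenyl)-2,3-dihydro-1H-indene-4,6-diol | Oc1ccc([C@@H]2c3c(O)cc(O)cc3[C@@H]([C@@H](O)c3ccc(O)cc3)[C@H]2c2cc(O)cc(O)c2)cc1 | target

**Totals**
Total step count: 19. Longest linear sequence: 18 (steps 1–6 and 8–19; step 7 is the side branch).

**Three steps most likely to fail**

Step 4, the anti-aldol. The magnesium-catalysed anti-aldol is best established for propionyl imides; with an arylacetyl imide the diastereomer ratio may be lower and retro-aldol easier. The fallback replaces the aldol by an anti-selective carbonyl allylation. It sets out from aldehyde 7 and the Grignard reagent 14 and rejoins the route at ketone 15, bypassing steps 5, 6 and 8. Reagent 14 is added to acrolein to give the allylic alcohol 1-[3,5-bis(benzyloxy)phenyl]prop-2-en-1-ol F1. Palladium-catalysed borylation with allylic transposition (B2pin2, [Pd(MeCN)4](BF4)2 cat., DMSO/MeOH) gives the linear (E)-cinnamyl-type pinacol boronate F2. Allylboration of 7 with F2 under chiral phosphoric acid catalysis ((R)-TRIP, toluene, −30 °C) passes through a closed chair transition state, so the E-boronate gives the anti product, (1R,2S)-2-[3,5-bis(benzyloxy)phenyl]-1-(4-bromophenyl)but-3-en-1-ol F3. Silylation (TBSOTf, 2,6-lutidine) gives the silyl ether F4. Oxidative cleavage of the vinyl group (OsO4 cat., NaIO4, 2,6-lutidine, dioxane/H2O) gives the aldehyde (2S,3R)-2-[3,5-bis(benzyloxy)phenyl]-3-(4-bromophenyl)-3-[(tert-butyldimethylsilyl)oxy]propanal F5. Addition of 14 at −78 °C gives the secondary alcohol F6, and Dess–Martin oxidation of F6 gives 15.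

Step 16, the ring closure. Two things can go wrong. The cation can lose the neighbouring proton to give a stilbene, and reprotonation would scramble C-2. The free second hydroxyl can also trap the cation as a tetrahydrofuran. The fallback makes that ether on purpose and opens it under aprotic, buffered conditions. It sets out from diol 26 and rejoins at indane 27. Mild acid at low temperature (camphorsulfonic acid 5 mol %, CH2Cl2, −40 °C) converts 26 by kinetic O-capture into (2RS,3S,4S,5R)-2-[4-(benzyloxy)phenyl]-3,4-bis[3,5-bis(benzyloxy)phenyl]-5-(4-bromophenyl)tetrahydrofuran F7. TMSOTf with 2,6-di-tert-butyl-4-methylpyridine in CH2Cl2 at −78 °C then opens F7 at the electron-rich benzylic C–O bond; any stilbene formed cannot be reprotonated, and the arene closes to the trimethylsilyl ether of 27, F8. K2CO3 in MeOH removes the silyl group from F8 to give 27.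

Step 19, the final hydrogenolysis. Once the ring para to the carbinol is a free phenol, the benzylic C–OH bond may itself be hydrogenolysed. The fallback changes the order of the last operations. It sets out from boronate 28 and rejoins at target 30. The five benzyl ethers of 28 are hydrogenolysed first (H2, Pd/C, EtOAc/MeOH), while the carbinol still sits on the electron-poor borylated ring, to give the pentaphenol boronate F9. The C–B bond of F9 is then oxidised with NaBO3·4H2O in THF/H2O at rt to give 30.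

**Further compounds**
F1 | step 4 | 1-[3,5-bis(benzyloxy)phenyl]prop-2-en-1-ol (racemic) | C=CC(O)c1cc(OCc2ccccc2)cc(OCc2ccccc2)c1
F2 | step 4 | (E)-2-{3-[3,5-bis(benzyloxy)phenyl]allyl}-4,4,5,5-tetramethyl-1,3,2-dioxaborolane | CC1(C)OB(C/C=C/c2cc(OCc3ccccc3)cc(OCc3ccccc3)c2)OC1(C)C
F3 | step 4 | (1R,2S)-2-[3,5-bis(benzyloxy)phenyl]-1-(4-bromophenyl)but-3-en-1-ol | C=C[C@@H](c1cc(OCc2ccccc2)cc(OCc2ccccc2)c1)[C@@H](O)c1ccc(Br)cc1
F4 | step 4 | tert-butyl{[(1R,2S)-2-[3,5-bis(benzyloxy)phenyl]-1-(4-bromophenyl)but-3-en-1-yl]oxy}dimethylsilane | C=C[C@@H](c1cc(OCc2ccccc2)cc(OCc2ccccc2)c1)[C@@H](O[Si](C)(C)C(C)(C)C)c1ccc(Br)cc1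
F5 | step 4 | (2S,3R)-2-[3,5-bis(benzyloxy)phenyl]-3-(4-bromophenyl)-3-[(tert-butyldimethylsilyl)oxy]propanal | O=C[C@@H](c1cc(OCc2ccccc2)cc(OCc2ccccc2)c1)[C@@H](O[Si](C)(C)C(C)(C)C)c1ccc(Br)cc1
F6 | step 4 | 1,2-bis[3,5-bis(benzyloxy)phenyl]-3-(4-bromophenyl)-3-[(tert-butyldimethylsilyl)oxy]propan-1-ol (C-1 epimers; C-2 and C-3 as in 15) | OC(c1cc(OCc2ccccc2)cc(OCc2ccccc2)c1)[C@@H](c1cc(OCc2ccccc2)cc(OCc2ccccc2)c1)[C@@H](O[Si](C)(C)C(C)(C)C)c1ccc(Br)cc1
F7 | step 16 | (2RS,3S,4S,5R)-2-[4-(benzyloxy)phenyl]-3,4-bis[3,5-bis(benzyloxy)phenyl]-5-(4-bromophenyl)tetrahydrofuran | C1(c2ccc(OCc3ccccc3)cc2)O[C@@H](c2ccc(Br)cc2)[C@H](c2cc(OCc3ccccc3)cc(OCc3ccccc3)c2)[C@H]1c1cc(OCc2ccccc2)cc(OCc2ccccc2)c1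
F8 | step 16 | {(R)-{(1S,2S,3R)-4,6-bis(benzyloxy)-3-[4-(benzyloxy)phenyl]-2-[3,5-bis(benzyloxy)phenyl]-2,3-dihydro-1H-inden-1-yl}(4-bromophenyl)methoxy}trimethylsilane | O(Cc1ccccc1)c1ccc([C@@H]2c3c(OCc4ccccc4)cc(OCc4ccccc4)cc3[C@@H]([C@@H](O[Si](C)(C)C)c3ccc(Br)cc3)[C@H]2c2cc(OCc3ccccc3)cc(OCc3ccccc3)c2)cc1
F9 | step 19 | (1S,2S,3R)-2-(3,5-dihydroxyphenyl)-1-{(R)-hydroxy[4-(4,4,5,5-tetramethyl-1,3,2-dioxaborolan-2-yl)phenyl]methyl}-3-(4-hydroxyphenyl)-2,3-dihydro-1H-indene-4,6-diol | Oc1ccc([C@@H]2c3c(O)cc(O)cc3[C@@H]([C@@H](O)c3ccc(B4OC(C)(C)C(C)(C)O4)cc3)[C@H]2c2cc(O)cc(O)c2)cc1
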